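## Structural features

The target is a germacranolide: a ten-membered carbocycle (C1–C10) trans-fused at C6/C7 to an α-methylene-γ-butyrolactone (C11–C13, lactone oxygen on C6). The ring holds two trisubstituted alkenes that are both cis within the ring. C4=C5 carries the C15 hydroxymethyl group trans to C6 (C3 cis to C6), and C1=C10 carries the C14 methyl ester with C2 cis to C9; both are E by the CIP rules. Four contiguous stereocentres run C6(R)–C7(S)–C8(S)–C9(S): lactone oxygen, ring-fusion hydrogen, isobutyrate and acetate. The C8/C9 threo-diol pattern is that of L-tartaric acid and C6 is that of (S)-5-(hydroxymethyl)butenolide. Fragile groups are the α-methylene lactone (Michael acceptor), two different secondary esters on neighbouring carbons (differentiation, acyl migration), a second enoate and a free primary allylic alcohol. The real difficulty is the strained ten-membered ring with two ring-cis trisubstituted alkenes that have no useful thermodynamic bias in an open chain, together with three different states on O8, O9 and O15. The key step exploits C4: it bears two different carbon groups (C15 and C3) while C5 bears only hydrogen and C6, which is the pattern of a C5 aldehyde turned into a C4 1,1-dibromoalkene. One of its bromides lies cis to the bulky C6 lactone carbon, so the two C–Br bonds can be substituted one after the other.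

## Logic of the disconnections

**28 back to 25.** The O15–benzyl bond, the acetyl C–O bond at O9 and the isobutyryl C–O bond at O8 are cut first (28 from 27, 27 from 26, 26 from 25). The esters are the most labile groups and belong at the end. O15 stays masked so that the acylations meet only two hydroxyls. The forward steps must tell O8 from O9 in 25 and must spare the α-methylene lactone.

**25 back to 21.** The two acetal C–O bonds (25 from 24) and the C11=C13 bond (24 from 21) are cut. The methylene group is the most electrophilic site and is added late, but before the diol is freed, so that the enolate chemistry meets neither free hydroxyls nor the secondary esters. The forward step must enolise the lactone in 21 and not the C14 enoate.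

**21 back to 19.** The C10–C14 bond is cut (21 from 20, 20 from 19). The ester-bearing trisubstituted alkene becomes a ring ketone, and the alkene geometry becomes a question of enolate geometry inside the ring. The forward step must enolise 19 toward C1, not C9, and give the enolate with C2 cis to C9.

**19 back to 14.** The C1–C10 ring bond is cut, opening the carbocycle to 18 with an iodide at C1 and an activated thioester at C10. A reductive acyl coupling needs no strong base and tolerates lactone, acetal and ethers. The cis C4=C5 alkene and the two trans-disubstituted five-membered rings of 18 bring the chain ends together. The forward step needs high dilution and must outrun reduction of the iodide. 18 comes from 14 by functional-group changes only (15, 16, 17).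

**14 back to 9, 12 and 11 (key disconnection).** Both carbon–carbon bonds at C4 are cut: C4–C15 and C3–C4. Three components of very different complexity meet at one carbon, and the alkene geometry is reduced to the order in which two bromides react. In 9 the C10 ester and the acetal are inert to aqueous carbonate and to organozinc, and C15 arrives already protected in 12. The first coupling must take only the bromide trans to C6 and the second must proceed with retention.

**9 back to 5.** The C4=C5 bond is cut (9 from 7 and 8), with C4 supplied by 8, and the aldehyde is traced to the silyl ether (7 from 6, 6 from 5). The olefination must not epimerise C6 or expose the acetal to acid.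

**5 back to 1 and 3.** The C7–C8 bond is cut (5 from 2 and 4), which divides the stereochemical array into two chiral-pool halves (2 from 1, 4 from 3). The C8 radical from 2 must add to C7 of 4 anti to the C6 substituent and must bond trans to the C9 ester on the dioxolane.

**11 back to 10.** The C–Zn bond is cut; direct metal insertion into the C–I bond of 10 must leave the silyl ether intact.

## Other disconnections considered

Alternative 1: The cut is the C8–C9 bond, which contracts the ten-membered ring to a cyclohexene (retro oxy-Cope).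
- **Forward step:** the potassium alkoxide (KH, 18-crown-6) of A2 would undergo an anionic oxy-Cope rearrangement to the enolate of cyclodecadienone A1. A2 is a cyclohex-2-enol with an (E)-2-(4-methoxybenzyloxy)vinyl group on the carbinol carbon C6 and, cis to it on C1, a β-(methoxymethoxy)acrylate arm.
- **In favour:** the ring arises by ring expansion without high dilution, which is better than the macrocyclisation of the chosen plan. The ring-cis C4=C5 geometry is inherited from the six-membered ring and cannot be lost, which is better than a catalyst-controlled selectivity. O8 and O9 arrive with different protecting groups, which is better than the acetal of the chosen plan. C1=C10 and its ester form in the same step, so triflation and carbonylation are not needed.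
- **Against:** all stereochemistry hangs on one chair transition state with the C1–C2 ring bond axial and both alkoxy groups equatorial. A boat, or the other chair, would give the C1=C10 isomer or the erythro diol. Both enol ethers must be geometrically pure, and the quaternary carbinol C6 has no chiral-pool counterpart. The enolate formed carries the C8 alkoxy group in the β position and could expel it. A1 has neither C11/C12 nor the C6 and C7 stereocentres; these would have to be set on a flexible ten-membered dienone.
- **Comparison:** on ring formation, alkene geometry and O8/O9 differentiation the alternative is the stronger plan; on C6/C7 it is the weaker. Mechanistically, one ordered pericyclic step stands against two catalyst-controlled couplings, a comparable risk. In step count it is shorter at the skeleton but longer before (A2) and after (lactone), so no clear gain overall.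

Alternative 2: The cut is the C7–C11 bond of the lactone.
- **Forward step:** Pd(PPh3)4 would ionise the C9 acetate of A4 (either C9 epimer) to a π-allyl complex over C7–C9. The sodium salt of the C6 phosphonoacetate would close on C7 in a 5-exo allylic alkylation to give the α-phosphono lactone A3.
- **In favour:** the phosphonate allows the α-methylene group to be made by a Horner–Wadsworth–Emmons reaction with formaldehyde under mild base. This is better than the strong-base Mannich sequence of the chosen plan. The C6/C7 trans relation comes from ring closure under substrate control, equal in kind to the anti radical addition used here.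
- **Against:** A3 has no ten-membered ring. The C2–C3 bond between two allylic carbons is still to be made, with the regiochemical ambiguity of allyl–allyl coupling. O8 and O9 are absent and would have to be added across C8=C9 of a dienoate beside three other alkenes, with only C7 to direct the face. The chosen plan imports both centres from the chiral pool. The C6 ester oxygen is itself doubly allylic, so its ionisation competes with that of the acetate. The C4 geometry is only deferred, since two oxygenated CH2 groups are told apart by protecting groups alone; on this point the alternative is equal at best.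
- **Comparison:** more steps would follow the key step than in the chosen plan.

Alternative 3: The cuts are C1–C2 and C9–C10, removing C1, C10 and C14 as methyl propiolate and contracting the carbocycle to eight members.
- **Forward step:** under ZrCl4 the silyl enol ether A6 (drawn as the trimethylsilyl ether) would add to methyl propiolate to give the bicyclo[6.2.0]decene A7. Its cyclobutene would open across C9–C2 and, after acidic work-up, give the alkylidene β-keto ester A5.
- **In favour:** one operation gives the ten-membered ring, C1=C10 and the C14 ester. This is better step economy than macrocyclisation, triflation and carbonylation. Strain release replaces high dilution, which is also better. O8 (ether) and O9 (ketone) are differentiated, again better. The lactone with C6 and C7 is already in place, which is equal.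
- **Against:** A6 is an eight-membered ring with a cis alkene and a trans-fused lactone, and is no easier to build than the ten-membered ring. Its enol ether must form toward C2 and away from the alkoxy-bearing C8. ZrCl4 is a strong Lewis acid toward the PMB ether, the primary silyl ether and the lactone. The C1=C10 geometry would be set by proton transfer under thermodynamic control. A5 is a doubly activated Michael acceptor with an epimerisable C8. The C9 ketone would have to be reduced with facial control from ring conformation alone, whereas the chosen plan takes C9 from the chiral pool.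
- **Comparison:** shorter after the key step, longer before it, with more mechanistic branch points than two cross-couplings.

Key step: step 8

Remark: atom labels C1–C15 follow germacranolide numbering in every intermediate. CIP descriptors at C6, C7 and C9 change along the route only because substituent priorities change. The C11 configuration of 22 and 23 is left open because that carbon becomes trigonal in 24.

## Steps

Step 1
Reactants: 1 dimethyl (4R,5R)-2,2-dimethyl-1,3-dioxolane-4,5-dicarboxylate
Product: 2 (4R,5R)-5-(methoxycarbonyl)-2,2-dimethyl-1,3-dioxolane-4-carboxylic acid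
Conditions: KOH (1.0 equiv), MeOH, 0 °C → rt; then aq HCl to pH 3, EtOAc
Reagents that add atoms: potassium hydroxide, [K+].[OH-]
Why: Mono-saponification of a C2-symmetric diester with one equivalent of hydroxide; the first carboxylate retards attack on the second ester, no stereocentre is touched and the trans-dioxolane is the stable isomer.

Step 2
Reactants: 3 (S)-5-(hydroxymethyl)furan-2(5H)-one
Product: 4 (S)-5-{[tert-butyl(dimethyl)silyl]oxymethyl}furan-2(5H)-one
Conditions: TBSCl, imidazole, CH2Cl2, 0 °C → rt
Reagents that add atoms: tert-butyldimethylsilyl chloride, CC(C)(C)[Si](C)(C)Cl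
Why: Standard imidazole-mediated silylation of a primary alcohol; the bulky silyl ether later shields the butenolide face syn to C5.

Step 3
Reactants: 2 (4R,5R)-5-(methoxycarbonyl)-2,2-dimethyl-1,3-dioxolane-4-carboxylic acid; 4 (S)-5-{[tert-butyl(dimethyl)silyl]oxymethyl}furan-2(5H)-one
Product: 5 methyl (4R,5S)-5-[(2S,3S)-2-{[tert-butyl(dimethyl)silyl]oxymethyl}-5-oxooxolan-3-yl]-2,2-dimethyl-1,3-dioxolane-4-carboxylate
Conditions: Ir[dF(CF3)ppy]2(dtbbpy)PF6 (1 mol%), K2HPO4, DMF, blue LEDs, rt
Reagents that add atoms: none
Why: Photoredox decarboxylative Giese addition: the excited trivalent iridium complex oxidises the carboxylate of 2, loss of CO2 gives the C8 dioxolanyl radical, which adds to C7 of 4, and the α-acyl radical is reduced by the divalent iridium species and protonated at C11. C7 is set by attack anti to the C6 silyloxymethyl group (trans lactone) and C8 by bond formation trans to the C9 ester on the dioxolane (net retention of the tartrate pattern).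

Step 4
Reactants: 5 methyl (4R,5S)-5-[(2S,3S)-2-{[tert-butyl(dimethyl)silyl]oxymethyl}-5-oxooxolan-3-yl]-2,2-dimethyl-1,3-dioxolane-4-carboxylate
Product: 6 methyl (4R,5S)-5-[(2S,3S)-2-(hydroxymethyl)-5-oxooxolan-3-yl]-2,2-dimethyl-1,3-dioxolane-4-carboxylate
Conditions: HF·pyridine, pyridine, THF, 0 °C → rt
Reagents that add atoms: none
Why: Fluoride cleavage of the primary silyl ether under buffered conditions that leave lactone, ester and acetal untouched.

Step 5
Reactants: 6 methyl (4R,5S)-5-[(2S,3S)-2-(hydroxymethyl)-5-oxooxolan-3-yl]-2,2-dimethyl-1,3-dioxolane-4-carboxylate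
Product: 7 methyl (4R,5S)-5-[(2S,3R)-2-formyl-5-oxooxolan-3-yl]-2,2-dimethyl-1,3-dioxolane-4-carboxylate
Conditions: Dess–Martin periodinane, CH2Cl2, 0 °C → rt; used at once
Reagents that add atoms: none
Why: Dess–Martin oxidation of the primary alcohol without base, so C6 (α to the new aldehyde) is not epimerised.

Step 6
Reactants: 7 methyl (4R,5S)-5-[(2S,3R)-2-formyl-5-oxooxolan-3-yl]-2,2-dimethyl-1,3-dioxolane-4-carboxylate; 8 carbon tetrabromide
Product: 9 methyl (4R,5S)-5-[(2S,3S)-2-(2,2-dibromoethenyl)-5-oxooxolan-3-yl]-2,2-dimethyl-1,3-dioxolane-4-carboxylate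
Conditions: PPh3, Zn dust, CH2Cl2, rt (ylide preformed); then 7, 0 °C → rt
Reagents that add atoms: none
Why: Corey–Fuchs (Ramirez) dibromo-olefination: the non-basic ylide Ph3P=CBr2 made from 8, PPh3 and Zn converts the C5 aldehyde into the 1,1-dibromoalkene and supplies C4; zinc takes up the bromine so the acetal sees no acid.

Step 7
Reactants: 10 tert-butyl(3-iodopropoxy)dimethylsilane
Product: 11 [3-(tert-butyldimethylsilyloxy)propyl]zinc iodide (titrated THF solution)
Conditions: Zn dust (activated with 1,2-dibromoethane and TMSCl), THF, 40 °C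
Reagents that add atoms: zinc, [Zn]
Why: Direct insertion of activated zinc into a primary C–I bond (Knochel-type preparation of functionalised alkylzinc halides); the silyl ether is inert.

Step 8
Reactants: 9 methyl (4R,5S)-5-[(2S,3S)-2-(2,2-dibromoethenyl)-5-oxooxolan-3-yl]-2,2-dimethyl-1,3-dioxolane-4-carboxylate; 12 potassium [(4-methoxybenzyloxy)methyl]trifluoroborate; 11 [3-(tert-butyldimethylsilyloxy)propyl]zinc iodide
Product: 14 methyl (4R,5S)-5-[(2R,3S)-2-[(1E)-5-{[tert-butyl(dimethyl)silyl]oxy}-2-[(4-methoxybenzyloxy)methyl]pent-1-enyl]-5-oxooxolan-3-yl]-2,2-dimethyl-1,3-dioxolane-4-carboxylate, via (Z)-bromoalkene 13 (not isolated)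
Conditions: 12 (1.15 equiv), Pd(PPh3)4 (7 mol%), Cs2CO3 (3 equiv), toluene/H2O (10:1), 60 °C; then rt, Pd(t-Bu3P)2 (10 mol%), 11 (4 equiv in THF), rt → 40 °C
Reagents that add atoms: none
Why: Zerovalent palladium from Pd(PPh3)4 inserts into the C4–Br bond trans to C6, because the cis bromide is shielded by the C6 lactone carbon; carbonate and water turn 12 into the boronate, and transmetallation with reductive elimination forms C4–C15 to give 13. The electron-rich, bulky Pd(t-Bu3P)2 then inserts into the remaining hindered C4–Br bond, 11 transmetallates and reductive elimination with retention forms C3–C4. The closest known reaction type is the trans-selective Suzuki–Miyaura monocoupling of 1,1-dibromoalkenes followed by Negishi alkylation of the resulting (Z)-bromoalkene with retention; the alkoxymethyltrifluoroborate is a new partner for the first stage. No ring is closed and no stereocentre is made; the step fixes the C4=C5 geometry (E, C3 cis to C6). Mono- versus double coupling and trans versus cis attack in the first stage are secured by the steric difference between the two bromides, the small excess of 12 and the less active phosphine. Retention in the second stage is secured by the fast oxidative addition and reductive elimination with t-Bu3P, which outrun isomerisation of the alkenylpalladium. The alkoxymethyl group has no β-hydrogen on carbon, so β-hydride elimination cannot intervene, and the excess of 11 also consumes the residual water. Lactone, methyl ester and acetal are inert to wet carbonate at 60 °C and to the organozinc, and the allylic C6–O bond is not ionised because the trisubstituted alkene binds zerovalent palladium poorly.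

Step 9
Reactants: 14 methyl (4R,5S)-5-[(2R,3S)-2-[(1E)-5-{[tert-butyl(dimethyl)silyl]oxy}-2-[(4-methoxybenzyloxy)methyl]pent-1-enyl]-5-oxooxolan-3-yl]-2,2-dimethyl-1,3-dioxolane-4-carboxylate
Product: 15 methyl (4R,5S)-5-[(2R,3S)-2-[(1E)-5-hydroxy-2-[(4-methoxybenzyloxy)methyl]pent-1-enyl]-5-oxooxolan-3-yl]-2,2-dimethyl-1,3-dioxolane-4-carboxylate
Conditions: HF·pyridine, pyridine, THF, 0 °C → rt
Reagents that add atoms: none
Why: Fluoride cleavage of the primary silyl ether at C1; acetal, PMB ether, lactone and ester are stable to buffered HF·pyridine.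

Step 10
Reactants: 15 methyl (4R,5S)-5-[(2R,3S)-2-[(1E)-5-hydroxy-2-[(4-methoxybenzyloxy)methyl]pent-1-enyl]-5-oxooxolan-3-yl]-2,2-dimethyl-1,3-dioxolane-4-carboxylate
Product: 16 methyl (4R,5S)-5-[(2R,3S)-2-[(1E)-5-iodo-2-[(4-methoxybenzyloxy)methyl]pent-1-enyl]-5-oxooxolan-3-yl]-2,2-dimethyl-1,3-dioxolane-4-carboxylate
Conditions: I2, PPh3, imidazole, CH2Cl2, 0 °C → rt
Reagents that add atoms: iodine, II
Why: Appel-type iodination of the primary alcohol by SN2 displacement of the oxyphosphonium group; no other group reacts.

Step 11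
Reactants: 16 methyl (4R,5S)-5-[(2R,3S)-2-[(1E)-5-iodo-2-[(4-methoxybenzyloxy)methyl]pent-1-enyl]-5-oxooxolan-3-yl]-2,2-dimethyl-1,3-dioxolane-4-carboxylate
Product: 17 (4R,5S)-5-[(2R,3S)-2-[(1E)-5-iodo-2-[(4-methoxybenzyloxy)methyl]pent-1-enyl]-5-oxooxolan-3-yl]-2,2-dimethyl-1,3-dioxolane-4-carboxylic acid
Conditions: Me3SnOH, 1,2-dichloroethane, 70 °C; then cold 0.1 M aq HCl wash
Reagents that add atoms: trimethyltin hydroxide, C[Sn](C)(C)O
Why: Me3SnOH hydrolysis is selective for the activated α-alkoxy methyl ester and does not epimerise C9; the γ-lactone, if opened, recloses on the acidic wash, and the weakly nucleophilic tin hydroxide should leave the primary iodide alone.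

Step 12
Reactants: 17 (4R,5S)-5-[(2R,3S)-2-[(1E)-5-iodo-2-[(4-methoxybenzyloxy)methyl]pent-1-enyl]-5-oxooxolan-3-yl]-2,2-dimethyl-1,3-dioxolane-4-carboxylic acid
Product: 18 S-pyridin-2-yl (4R,5S)-5-[(2R,3S)-2-[(1E)-5-iodo-2-[(4-methoxybenzyloxy)methyl]pent-1-enyl]-5-oxooxolan-3-yl]-2,2-dimethyl-1,3-dioxolane-4-carbothioate
Conditions: 2,2'-dipyridyl disulfide, PPh3 (premixed), CH2Cl2, rt, short reaction time
Reagents that add atoms: 2,2'-dipyridyl disulfide, c1ccc(SSc2ccccn2)nc1
Why: Mukaiyama redox condensation of the acid to the 2-pyridyl thioester; premixing consumes PPh3 before it can alkylate at the C1 iodide.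

Step 13
Reactants: 18 S-pyridin-2-yl (4R,5S)-5-[(2R,3S)-2-[(1E)-5-iodo-2-[(4-methoxybenzyloxy)methyl]pent-1-enyl]-5-oxooxolan-3-yl]-2,2-dimethyl-1,3-dioxolane-4-carbothioate
Product: 19 (4E,6R,7S,8S,9R)-8,9-(isopropylidenedioxy)-15-(4-methoxybenzyloxy)-10-oxo-13,14-dinorgermacr-4-en-12,6-olide (ten-membered ketone with trans-fused lactone and dioxolane)
Conditions: NiBr2(dtbbpy) (1 equiv), Cp2ZrCl2 (3 equiv), Zn dust (10 equiv), DMI/THF, rt, syringe-pump addition of 18 (final 2 mM)
Reagents that add atoms: none
Why: Nickel/zirconium-mediated reductive ketone synthesis from an alkyl iodide and a 2-pyridyl thioester, run intramolecularly at high dilution: zerovalent nickel inserts into the C10–S bond, the C1 radical from the iodide is captured by the acylnickel species and reductive elimination forms C1–C10; Cp2ZrCl2 takes up the thiolate and Zn is the terminal reductant. The cis C4=C5 alkene and the two trans-disubstituted five-membered rings hold the chain ends close; no stereocentre is formed.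

Step 14
Reactants: 19 (4E,6R,7S,8S,9R)-8,9-(isopropylidenedioxy)-15-(4-methoxybenzyloxy)-10-oxo-13,14-dinorgermacr-4-en-12,6-olide
Product: 20 (1(10)E,4E,6R,7S,8S,9R)-8,9-(isopropylidenedioxy)-15-(4-methoxybenzyloxy)-10-(trifluoromethanesulfonyloxy)-13,14-dinorgermacra-1(10),4-dien-12,6-olide
Conditions: KHMDS (1.05 equiv), THF, −78 °C; PhNTf2, −78 → −40 °C
Reagents that add atoms: N-phenylbis(trifluoromethanesulfonimide), O=S(=O)(N(c1ccccc1)S(=O)(=O)C(F)(F)F)C(F)(F)F
Why: Kinetic enolisation toward the C1 methylene (the C9–H is hindered and poorly aligned within the dioxolane) and O-triflation of the ketone enolate, which is formed in preference to the less acidic lactone enolate; the ten-membered ring should accommodate the enolate only with C2 cis to C9, which fixes the C1=C10 geometry.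

Step 15
Reactants: 20 (1(10)E,4E,6R,7S,8S,9R)-8,9-(isopropylidenedioxy)-15-(4-methoxybenzyloxy)-10-(trifluoromethanesulfonyloxy)-13,14-dinorgermacra-1(10),4-dien-12,6-olide
Product: 21 methyl (1(10)E,4E,6R,7S,8S,9S)-8,9-(isopropylidenedioxy)-15-(4-methoxybenzyloxy)-13-norgermacra-1(10),4-dien-12,6-olid-14-oate
Conditions: Pd(OAc)2 (10 mol%), PPh3 (20 mol%), CO (1 atm), MeOH, Et3N, DMF, rt → 40 °C
Reagents that add atoms: carbon monoxide, [C-]#[O+]; methanol, CO
Why: Palladium-catalysed methoxycarbonylation of an enol triflate (oxidative addition, CO insertion, methanolysis of the acylpalladium) with retention of alkene geometry; it installs C14.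

Step 16
Reactants: 21 methyl (1(10)E,4E,6R,7S,8S,9S)-8,9-(isopropylidenedioxy)-15-(4-methoxybenzyloxy)-13-norgermacra-1(10),4-dien-12,6-olid-14-oate
Product: 24 methyl (1(10)E,4E,6R,7S,8S,9S)-8,9-(isopropylidenedioxy)-15-(4-methoxybenzyloxy)germacra-1(10),4,11(13)-trien-12,6-olid-14-oate, via Mannich base 22 (not isolated), via ammonium iodide 23 (not isolated)
Conditions: LiHMDS, THF, −78 °C; CH2=NMe2+ I−, −78 → 0 °C; then MeI, rt; then sat. aq NaHCO3, rt
Reagents that add atoms: N,N-dimethylmethyleneiminium iodide (Eschenmoser's salt), C=[N+](C)C.[I-]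
Why: Lactone α-methylenation by Mannich reaction of the lithium enolate, N-methylation and base-induced elimination of trimethylamine; at −78 °C the lactone α-CH2 should be deprotonated faster than the γ-position of the hindered enoate.

Step 17
Reactants: 24 methyl (1(10)E,4E,6R,7S,8S,9S)-8,9-(isopropylidenedioxy)-15-(4-methoxybenzyloxy)germacra-1(10),4,11(13)-trien-12,6-olid-14-oate
Product: 25 methyl (1(10)E,4E,6R,7R,8S,9S)-8,9-dihydroxy-15-(4-methoxybenzyloxy)germacra-1(10),4,11(13)-trien-12,6-olid-14-oate
Conditions: AcOH/H2O (4:1), 50 °C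
Reagents that add atoms: none
Why: Acid-catalysed hydrolysis of the isopropylidene acetal; the PMB ether, both enoates and the lactone are stable to this weak aqueous acid.

Step 18
Reactants: 25 methyl (1(10)E,4E,6R,7R,8S,9S)-8,9-dihydroxy-15-(4-methoxybenzyloxy)germacra-1(10),4,11(13)-trien-12,6-olid-14-oate
Product: 26 methyl (1(10)E,4E,6R,7S,8S,9S)-9-hydroxy-15-(4-methoxybenzyloxy)-8-(2-methylpropanoyloxy)germacra-1(10),4,11(13)-trien-12,6-olid-14-oate
Conditions: isobutyric anhydride (1.1 equiv), 2,4,6-collidine, DMAP (5 mol%), CH2Cl2, −40 → 0 °C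
Reagents that add atoms: isobutyric anhydride, CC(C)C(=O)OC(=O)C(C)C
Why: Regioselective DMAP-catalysed acylation: O8 is an ordinary secondary hydroxyl, whereas O9 is inductively deactivated by the acrylate carbon C10 and shielded by the adjacent C14 ester, so the branched acyl group should go to O8 at low temperature.

Step 19
Reactants: 26 methyl (1(10)E,4E,6R,7S,8S,9S)-9-hydroxy-15-(4-methoxybenzyloxy)-8-(2-methylpropanoyloxy)germacra-1(10),4,11(13)-trien-12,6-olid-14-oate
Product: 27 methyl (1(10)E,4E,6R,7S,8S,9S)-9-acetoxy-15-(4-methoxybenzyloxy)-8-(2-methylpropanoyloxy)germacra-1(10),4,11(13)-trien-12,6-olid-14-oate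
Conditions: Ac2O, pyridine, DMAP (cat.), CH2Cl2, 0 °C → rt
Reagents that add atoms: acetic anhydride, CC(=O)OC(C)=O
Why: Acetylation of the only remaining free hydroxyl (allylic O9) under standard DMAP catalysis; O15 is still protected.

Step 20
Reactants: 27 methyl (1(10)E,4E,6R,7S,8S,9S)-9-acetoxy-15-(4-methoxybenzyloxy)-8-(2-methylpropanoyloxy)germacra-1(10),4,11(13)-trien-12,6-olid-14-oate
Product: 28 methyl (1(10)E,4E,6R,7S,8S,9S)-9-acetoxy-15-hydroxy-8-(2-methylpropanoyloxy)germacra-1(10),4,11(13)-trien-12,6-olid-14-oate (CNP0242134.2)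
Conditions: DDQ, CH2Cl2/pH 7 phosphate buffer (10:1), 0 °C → rt
Reagents that add atoms: none
Why: Oxidative cleavage of the PMB ether with DDQ (hydride abstraction, hydrolysis of the oxocarbenium ion) under neutral conditions that spare the esters, the α-methylene lactone and the alkenes.

## Compound list

1 | dimethyl (4R,5R)-2,2-dimethyl-1,3-dioxolane-4,5-dicarboxylate | COC(=O)[C@@H]1OC(C)(C)O[C@H]1C(=O)OC | starting material
2 | (4R,5R)-5-(methoxycarbonyl)-2,2-dimethyl-1,3-dioxolane-4-carboxylic acid | OC(=O)[C@@H]1OC(C)(C)O[C@H]1C(=O)OC | intermediate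
3 | (S)-5-(hydroxymethyl)furan-2(5H)-one | O=C1C=C[C@@H](CO)O1 | starting material
4 | (S)-5-{[tert-butyl(dimethyl)silyl]oxymethyl}furan-2(5H)-one | O=C1C=C[C@@H](CO[Si](C)(C)C(C)(C)C)O1 | intermediate
5 | methyl (4R,5S)-5-[(2S,3S)-2-{[tert-butyl(dimethyl)silyl]oxymethyl}-5-oxooxolan-3-yl]-2,2-dimethyl-1,3-dioxolane-4-carboxylate | O=C1C[C@H]([C@@H]2OC(C)(C)O[C@H]2C(=O)OC)[C@H](O1)CO[Si](C)(C)C(C)(C)C | intermediate
6 | methyl (4R,5S)-5-[(2S,3S)-2-(hydroxymethyl)-5-oxooxolan-3-yl]-2,2-dimethyl-1,3-dioxolane-4-carboxylate | O=C1C[C@H]([C@@H]2OC(C)(C)O[C@H]2C(=O)OC)[C@H](O1)CO | intermediate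
7 | methyl (4R,5S)-5-[(2S,3R)-2-formyl-5-oxooxolan-3-yl]-2,2-dimethyl-1,3-dioxolane-4-carboxylate | O=C1C[C@H]([C@@H]2OC(C)(C)O[C@H]2C(=O)OC)[C@H](O1)C=O | intermediate
8 | carbon tetrabromide | BrC(Br)(Br)Br | starting material
9 | methyl (4R,5S)-5-[(2S,3S)-2-(2,2-dibromoethenyl)-5-oxooxolan-3-yl]-2,2-dimethyl-1,3-dioxolane-4-carboxylate | O=C1C[C@H]([C@@H]2OC(C)(C)O[C@H]2C(=O)OC)[C@H](O1)C=C(Br)Br | intermediate
10 | tert-butyl(3-iodopropoxy)dimethylsilane | ICCCO[Si](C)(C)C(C)(C)C | starting material
11 | [3-(tert-butyldimethylsilyloxy)propyl]zinc iodide | I[Zn]CCCO[Si](C)(C)C(C)(C)C | intermediate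
12 | potassium [(4-methoxybenzyloxy)methyl]trifluoroborate | COc1ccc(COC[B-](F)(F)F)cc1.[K+] | starting material
13 | methyl (4R,5S)-5-[(2S,3S)-2-[(1Z)-2-bromo-3-(4-methoxybenzyloxy)prop-1-enyl]-5-oxooxolan-3-yl]-2,2-dimethyl-1,3-dioxolane-4-carboxylate (formed in the flask, not isolated) | O=C1C[C@H]([C@@H]2OC(C)(C)O[C@H]2C(=O)OC)[C@H](O1)/C=C(/COCc1ccc(OC)cc1)Br | intermediate
14 | methyl (4R,5S)-5-[(2R,3S)-2-[(1E)-5-{[tert-butyl(dimethyl)silyl]oxy}-2-[(4-methoxybenzyloxy)methyl]pent-1-enyl]-5-oxooxolan-3-yl]-2,2-dimethyl-1,3-dioxolane-4-carboxylate | O=C1C[C@H]([C@@H]2OC(C)(C)O[C@H]2C(=O)OC)[C@H](O1)/C=C(/COCc1ccc(OC)cc1)CCCO[Si](C)(C)C(C)(C)C | intermediate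
15 | methyl (4R,5S)-5-[(2R,3S)-2-[(1E)-5-hydroxy-2-[(4-methoxybenzyloxy)methyl]pent-1-enyl]-5-oxooxolan-3-yl]-2,2-dimethyl-1,3-dioxolane-4-carboxylate | O=C1C[C@H]([C@@H]2OC(C)(C)O[C@H]2C(=O)OC)[C@H](O1)/C=C(/COCc1ccc(OC)cc1)CCCO | intermediate
16 | methyl (4R,5S)-5-[(2R,3S)-2-[(1E)-5-iodo-2-[(4-methoxybenzyloxy)methyl]pent-1-enyl]-5-oxooxolan-3-yl]-2,2-dimethyl-1,3-dioxolane-4-carboxylate | O=C1C[C@H]([C@@H]2OC(C)(C)O[C@H]2C(=O)OC)[C@H](O1)/C=C(/COCc1ccc(OC)cc1)CCCI | intermediate
17 | (4R,5S)-5-[(2R,3S)-2-[(1E)-5-iodo-2-[(4-methoxybenzyloxy)methyl]pent-1-enyl]-5-oxooxolan-3-yl]-2,2-dimethyl-1,3-dioxolane-4-carboxylic acid | O=C1C[C@H]([C@@H]2OC(C)(C)O[C@H]2C(=O)O)[C@H](O1)/C=C(/COCc1ccc(OC)cc1)CCCI | intermediate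
18 | S-pyridin-2-yl (4R,5S)-5-[(2R,3S)-2-[(1E)-5-iodo-2-[(4-methoxybenzyloxy)methyl]pent-1-enyl]-5-oxooxolan-3-yl]-2,2-dimethyl-1,3-dioxolane-4-carbothioate | O=C1C[C@H]([C@@H]2OC(C)(C)O[C@H]2C(=O)Sc2ccccn2)[C@H](O1)/C=C(/COCc1ccc(OC)cc1)CCCI | intermediate
19 | (4E,6R,7S,8S,9R)-8,9-(isopropylidenedioxy)-15-(4-methoxybenzyloxy)-10-oxo-13,14-dinorgermacr-4-en-12,6-olide | C1C(=O)O[C@@H]2/C=C(/COCc3ccc(OC)cc3)CCCC(=O)[C@@H]3OC(C)(C)O[C@H]3[C@@H]12 | intermediate
20 | (1(10)E,4E,6R,7S,8S,9R)-8,9-(isopropylidenedioxy)-15-(4-methoxybenzyloxy)-10-(trifluoromethanesulfonyloxy)-13,14-dinorgermacra-1(10),4-dien-12,6-olide | C1C(=O)O[C@@H]2/C=C(/COCc3ccc(OC)cc3)CC/C=C(/OS(=O)(=O)C(F)(F)F)[C@@H]3OC(C)(C)O[C@H]3[C@@H]12 | intermediate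
21 | methyl (1(10)E,4E,6R,7S,8S,9S)-8,9-(isopropylidenedioxy)-15-(4-methoxybenzyloxy)-13-norgermacra-1(10),4-dien-12,6-olid-14-oate | C1C(=O)O[C@@H]2/C=C(/COCc3ccc(OC)cc3)CC/C=C(/C(=O)OC)[C@@H]3OC(C)(C)O[C@H]3[C@@H]12 | intermediate
22 | 13-(dimethylamino)-11,13-dihydro derivative of 24 (Mannich base, C11 configuration open; formed in the flask, not isolated) | CN(C)CC1C(=O)O[C@@H]2/C=C(/COCc3ccc(OC)cc3)CC/C=C(/C(=O)OC)[C@@H]3OC(C)(C)O[C@H]3[C@@H]12 | intermediate
23 | 13-(trimethylammonio)-11,13-dihydro derivative of 24, iodide (C11 configuration open; formed in the flask, not isolated) | C[N+](C)(C)CC1C(=O)O[C@@H]2/C=C(/COCc3ccc(OC)cc3)CC/C=C(/C(=O)OC)[C@@H]3OC(C)(C)O[C@H]3[C@@H]12.[I-] | intermediate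
24 | methyl (1(10)E,4E,6R,7S,8S,9S)-8,9-(isopropylidenedioxy)-15-(4-methoxybenzyloxy)germacra-1(10),4,11(13)-trien-12,6-olid-14-oate | C=C1C(=O)O[C@@H]2/C=C(/COCc3ccc(OC)cc3)CC/C=C(/C(=O)OC)[C@@H]3OC(C)(C)O[C@H]3[C@@H]12 | intermediate
25 | methyl (1(10)E,4E,6R,7R,8S,9S)-8,9-dihydroxy-15-(4-methoxybenzyloxy)germacra-1(10),4,11(13)-trien-12,6-olid-14-oate | C=C1C(=O)O[C@@H]2/C=C(/COCc3ccc(OC)cc3)CC/C=C(/C(=O)OC)[C@H](O)[C@@H](O)[C@@H]12 | intermediate
26 | methyl (1(10)E,4E,6R,7S,8S,9S)-9-hydroxy-15-(4-methoxybenzyloxy)-8-(2-methylpropanoyloxy)germacra-1(10),4,11(13)-trien-12,6-olid-14-oate | C=C1C(=O)O[C@@H]2/C=C(/COCc3ccc(OC)cc3)CC/C=C(/C(=O)OC)[C@H](O)[C@@H](OC(=O)C(C)C)[C@@H]12 | intermediate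
27 | methyl (1(10)E,4E,6R,7S,8S,9S)-9-acetoxy-15-(4-methoxybenzyloxy)-8-(2-methylpropanoyloxy)germacra-1(10),4,11(13)-trien-12,6-olid-14-oate | C=C1C(=O)O[C@@H]2/C=C(/COCc3ccc(OC)cc3)CC/C=C(/C(=O)OC)[C@H](OC(C)=O)[C@@H](OC(=O)C(C)C)[C@@H]12 | intermediate
28 | methyl (1(10)E,4E,6R,7S,8S,9S)-9-acetoxy-15-hydroxy-8-(2-methylpropanoyloxy)germacra-1(10),4,11(13)-trien-12,6-olid-14-oate (CNP0242134.2) | C=C1C(=O)O[C@@H]2/C=C(/CO)CC/C=C(/C(=O)OC)[C@H](OC(C)=O)[C@@H](OC(=O)C(C)C)[C@@H]12 | target

## Step count and least certain steps

Total step count: 20. Longest linear sequence: 18 steps (steps 1, 3–6, 8–20).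

**Step 8 (key step).** The sp3 alkoxymethyl boron species may transmetallate slowly at 60 °C. Double coupling, erosion of the trans selectivity or hydrolysis of the C10 ester could then compete. In the second stage, protonolysis of the organozinc by residual water, or isomerisation of the alkenylpalladium, would lower the geometric purity. Fallback: from 9, a trans-selective Stille monocoupling with (tributylstannyl)methanol (Pd2(dba)3, tri(2-furyl)phosphine, toluene, 80 °C) would give the (Z)-bromo allylic alcohol F1. Protection with 4-methoxybenzyl 2,2,2-trichloroacetimidate and catalytic La(OTf)3 gives 13, now isolated and dried. A separate anhydrous Negishi coupling with 11 and Pd(t-Bu3P)2 returns to the route at 14.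

**Step 13.** Intermolecular ketone formation and reduction of the C1–I bond to C–H may outrun the entropically disfavoured ten-membered closure. Fallback: from 17, ethanethiol, EDC and DMAP give the S-ethyl thioester F2. Zinc insertion into the C1–I bond (activated Zn, DMA) gives the alkylzinc iodide F3. Under high dilution with PdCl2(PPh3)2 this undergoes an intramolecular Fukuyama coupling and rejoins the route at 19. The organometallic is preformed and the acyl transfer is a two-electron palladium process, not a nickel radical pathway.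

**Step 14.** Enolisation may go toward C9, with epimerisation there or β-elimination that opens the dioxolane, or may give the ring-trans enolate; either means loss of regio- or geometric control. Fallback: from 19, 1,2-bis(tert-butyldimethylsilyl)hydrazine and catalytic Sc(OTf)3 give the N-silyl hydrazone F4. Iodine and tetramethylguanidine (Barton vinyl iodide synthesis) give the vinyl iodide F5 without any enolate. Palladium-catalysed methoxycarbonylation of F5 under the conditions of step 15 rejoins the route at 21.

**Step 18.** Discrimination between O8 and O9 may be poor, and the acyl group may migrate between them. Fallback: from 25, the dibutylstannylene acetal (Bu2SnO, toluene, 80 °C) is treated with acetic anhydride. Reaction is expected at the more acidic allylic O9 and would give the 9-acetate F6. Isobutyric anhydride and DMAP then acylate O8, and the route is rejoined at 27.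

**Step 3.** Facial control at C7 or C8 may be incomplete, and the phosphate base may racemise 4 through its dienolate. Fallback: from 2, N-hydroxyphthalimide, DIC and DMAP give the N-(acyloxy)phthalimide F7. Reductive fragmentation (Ru(bpy)3(PF6)2, Hantzsch ester, i-Pr2NEt, blue LEDs, CH2Cl2) in the presence of 4 generates the same C8 radical without inorganic base and rejoins the route at 5.

## Further compounds

F1 | step 8 | methyl (4R,5S)-5-[(2S,3S)-2-[(1Z)-2-bromo-3-hydroxyprop-1-enyl]-5-oxooxolan-3-yl]-2,2-dimethyl-1,3-dioxolane-4-carboxylate | O=C1C[C@H]([C@@H]2OC(C)(C)O[C@H]2C(=O)OC)[C@H](O1)/C=C(/CO)Br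
F2 | step 13 | S-ethyl (4R,5S)-5-[(2R,3S)-2-[(1E)-5-iodo-2-[(4-methoxybenzyloxy)methyl]pent-1-enyl]-5-oxooxolan-3-yl]-2,2-dimethyl-1,3-dioxolane-4-carbothioate | O=C1C[C@H]([C@@H]2OC(C)(C)O[C@H]2C(=O)SCC)[C@H](O1)/C=C(/COCc1ccc(OC)cc1)CCCI
F3 | step 13 | alkylzinc iodide from F2 (C1–ZnI) | O=C1C[C@H]([C@@H]2OC(C)(C)O[C@H]2C(=O)SCC)[C@H](O1)/C=C(/COCc1ccc(OC)cc1)CCC[Zn]I
F4 | step 14 | N-(tert-butyldimethylsilyl)hydrazone of 19 at C10 | C1C(=O)O[C@@H]2/C=C(/COCc3ccc(OC)cc3)CCCC(=NN[Si](C)(C)C(C)(C)C)[C@@H]3OC(C)(C)O[C@H]3[C@@H]12
F5 | step 14 | (1(10)E,4E,6R,7S,8S,9R)-10-iodo-8,9-(isopropylidenedioxy)-15-(4-methoxybenzyloxy)-13,14-dinorgermacra-1(10),4-dien-12,6-olide (C2 cis to C9) | C1C(=O)O[C@@H]2/C=C(/COCc3ccc(OC)cc3)CC/C=C(/I)[C@@H]3OC(C)(C)O[C@H]3[C@@H]12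
F6 | step 18 | methyl (1(10)E,4E,6R,7R,8S,9S)-9-acetoxy-8-hydroxy-15-(4-methoxybenzyloxy)germacra-1(10),4,11(13)-trien-12,6-olid-14-oate | C=C1C(=O)O[C@@H]2/C=C(/COCc3ccc(OC)cc3)CC/C=C(/C(=O)OC)[C@H](OC(C)=O)[C@@H](O)[C@@H]12
F7 | step 3 | 4-(1,3-dioxoisoindolin-2-yl) 5-methyl (4R,5R)-2,2-dimethyl-1,3-dioxolane-4,5-dicarboxylate | O=C(ON1C(=O)c2ccccc2C1=O)[C@@H]1OC(C)(C)O[C@H]1C(=O)OC
A1 | alternative 1 | cyclodecadienone with C8 PMB ether, C9 MOM ether and C6 ketone | C1[C@H](OCc2ccc(OC)cc2)[C@@H](OCOC)/C(C(=O)OC)=C\CC/C(CO[Si](C)(C)C(C)(C)C)=C\C1=O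
A2 | alternative 1 | (1R,6S)-configured cis-dialkenyl cyclohex-2-enol: (E)-2-(4-methoxybenzyloxy)vinyl on the carbinol carbon, (Z)-β-(methoxymethoxy)acrylate arm on the neighbouring carbon | O[C@]1(/C=C/OCc2ccc(OC)cc2)C=C(CO[Si](C)(C)C(C)(C)C)CC[C@H]1/C(C(=O)OC)=C/OCOC
A3 | alternative 2 | α-phosphono lactone with the C8=C9 dienoate arm | CCOP(=O)(OCC)[C@@H]1C(=O)O[C@H](/C=C(/CO[Si](C)(C)C(C)(C)C)COCc2ccc(OC)cc2)[C@H]1/C=C/C(C(=O)OC)=C\COCc1ccc(OC)cc1
A4 | alternative 2 | C6 diethylphosphonoacetate with C9 allylic acetate (C9 configuration open) | CCOP(=O)(OCC)CC(=O)O[C@H](/C=C(/CO[Si](C)(C)C(C)(C)C)COCc1ccc(OC)cc1)/C=C/C(OC(C)=O)/C(C(=O)OC)=C\COCc1ccc(OC)cc1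
A5 | alternative 3 | ten-membered alkylidene β-keto ester | O=C1/C(C(=O)OC)=C\CC/C(CO[Si](C)(C)C(C)(C)C)=C\[C@H]2OC(=O)C[C@@H]2[C@@H]1OCc1ccc(OC)cc1
A6 | alternative 3 | lactone-fused eight-membered trimethylsilyl enol ether (C9=C2) | C[Si](C)(C)OC1=CC/C(CO[Si](C)(C)C(C)(C)C)=C\[C@H]2OC(=O)C[C@@H]2[C@@H]1OCc1ccc(OC)cc1
A7 | alternative 3 | bicyclo[6.2.0]decene cyclobutene adduct (C2 and C9 configuration open) | C[Si](C)(C)OC13C(C(=O)OC)=CC3C/C(CO[Si](C)(C)C(C)(C)C)=C\[C@H]2OC(=O)C[C@@H]2[C@@H]1OCc1ccc(OC)cc1
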